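**Plan**

1. Retrosynthetic cuts: C3–C4 of ring A (the ring-closing bond); then C8=C17 (Wittig) and C13=C14 (Horner–Wadsworth–Emmons); then C9–C11 (Michael) and C10–C1 (conjugate addition); finally the C4···C7 bond is put back, which turns ring B plus its C4 appendage into the pinane skeleton of (1R,5R)-verbenone.
2. Mapping: the six-membered ring C1–C2–C3–C4–C5–C7 of verbenone is labdane C7, C8, C9, C10, C5, C6 (ring B); its CMe2 bridge is C4 with C18 and C19; its vinylic methyl is C20. The cyclobutane is a temporary ring that stores C4 as a latent isopropenyl group, and the enone supplies the C8 carbonyl, the C9 nucleophile and the C10 acceptor.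
3. Forward order: vinyl to C10 (cuprate), oxobutyl to C9 (Mukaiyama–Michael), E-enoate (olefination), cyclobutane fragmentation (ring B freed, isopropenyl on C5, C8 masked as enol acetate), hydroformylation (C1–C2–C3 chain ending in the C3 aldehyde). Ring A is then closed last, followed by methylenation, saponification and acetylation.
4. Enabling feature: C4 is a fully substituted carbon bearing two methyls next to the C3 carbinol, so it can be generated as a tertiary radical by Markovnikov hydrogen-atom transfer to an isopropenyl group on C5 and joined to a C3 aldehyde. The trans C5/C10 substituents on ring B preorganise a chair 6-exo closure to the trans-decalin.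
5. Stereochemistry: C5 from verbenone; C10 by cuprate addition anti to the CMe2 bridge; C3 in the ring closure (equatorial oxygen); C9 by enolate equilibration of the C8 ketone in the decalin; 13E from the olefination.

Key step: step 6

Remark: commercial (1R,5R)-(+)-verbenone is taken to be enantiomerically pure (material of lower purity would first be enriched), since all absolute stereocontrol rests on it.

**Route**

Step 1
Reactants: 1 (1R,5R)-(+)-verbenone; 2 vinylmagnesium bromide
Product: 4 4,6,6-trimethyl-2-(trimethylsilyloxy)-4-vinylbicyclo[3.1.1]hept-2-ene (vinyl anti to the CMe2 bridge), via bromomagnesium enolate 3 (not isolated)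
Conditions: CH2=CHMgBr (1.5 equiv), CuBr·SMe2 (10 mol %), Me3SiCl (2 equiv), THF, −78 → −30 °C; Et3N, pentane, cold aq NaHCO3
Reagents that add atoms: chlorotrimethylsilane, C[Si](C)(C)Cl
Why: Copper-catalysed conjugate addition of the vinyl Grignard reagent to the β,β-disubstituted enone, accelerated by Me3SiCl which traps the enolate as its silyl enol ether, should deliver vinyl to the face of C4 opposite the CMe2 bridge (the usual sense for cuprate additions to verbenone), which sets the quaternary carbon that becomes C10 with vinyl trans to the bridge carbon that becomes C4.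

Step 2
Reactants: 4 silyl enol ether; 5 methyl vinyl ketone
Product: 6 4,6,6-trimethyl-3-(3-oxobutyl)-4-vinylbicyclo[3.1.1]heptan-2-one (vinyl and oxobutyl both anti to the CMe2 bridge)
Conditions: 5 (1.5 equiv), BF3·OEt2 (1.0 equiv), i-PrOH (1.0 equiv), CH2Cl2–MeNO2, −78 → −20 °C
Reagents that add atoms: none
Why: Lewis-acid-promoted Mukaiyama–Michael addition of the regiodefined silyl enol ether (the other α-position is a bridgehead and cannot enolise) places the four-carbon chain on the future C9; attack anti to the CMe2 bridge is expected, but this centre is provisional and is reset in step 7.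

Step 3
Reactants: 6 diketone; 7 trimethyl phosphonoacetate
Product: 8 methyl (2E)-3-methyl-5-(4,6,6-trimethyl-2-oxo-4-vinylbicyclo[3.1.1]hept-3-yl)pent-2-enoate (configuration as 6)
Conditions: 7 (2.0 equiv), NaH (1.9 equiv), THF, 0 → 40 °C
Reagents that add atoms: none
Why: Horner–Wadsworth–Emmons olefination should occur only at the unhindered methyl ketone (the ring ketone lies between a bridgehead and a tertiary carbon next to a quaternary one) and favour the E-enoate, the minor Z-isomer being removed by chromatography.

Step 4
Reactants: 8 bicyclic keto enoate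
Product: 9 methyl (2E)-5-[2-acetoxy-6-methyl-5-(prop-1-en-2-yl)-6-vinylcyclohex-2-en-1-yl]-3-methylpent-2-enoate (isopropenyl trans to vinyl and cis to the ring methyl; side chain cis to vinyl)
Conditions: BF3·OEt2 (1.2 equiv), Zn(OAc)2 (0.5 equiv), Ac2O, 0 °C → rt
Reagents that add atoms: acetic anhydride, CC(=O)OC(C)=O
Why: Lewis-acid-mediated fragmentation of the cyclobutyl ketone (a known reaction of nopinone-type ketones) cleaves the strained bridgehead–CMe2 bond to a boron enolate and a tertiary cation, which loses a methyl proton to give the isopropenyl group while the enolate is acetylated on the former bridgehead side; no stereocentre is touched, so the trans relation of the future C5 and C10 substituents follows from step 1.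

Step 5
Reactants: 9 ring B enol acetate
Product: 10 methyl (2E)-5-[2-acetoxy-6-methyl-6-(3-oxopropyl)-5-(prop-1-en-2-yl)cyclohex-2-en-1-yl]-3-methylpent-2-enoate (configuration as 9)
Conditions: Rh(acac)(CO)2 (1 mol %), PPh3 (20 mol %), CO/H2 (1:1, 10 bar), toluene, 60 °C
Reagents that add atoms: carbon monoxide, [C-]#[O+]
Why: Rhodium-catalysed hydroformylation should select the monosubstituted vinyl group over the 1,1-disubstituted isopropenyl and the trisubstituted enol acetate and enoate, and gives only the linear aldehyde because the branched position is neopentylic, which completes the C1–C2–C3 chain with C3 as aldehyde.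

Step 6
Reactants: 10 aldehyde
Product: 11 methyl 8-acetoxy-3β-hydroxy-17-nor-9βH-labda-7,13E-dien-15-oate (trans-fused, 5α-H, 10β-methyl, side chain at C9 still α)
Conditions: Fe(acac)3 (1.0 equiv), PhSiH3 (2.5 equiv), EtOH–THF 1:1 (0.02 M), 60 °C
Reagents that add atoms: none
Why: Fe(acac)3 and PhSiH3 in ethanol generate a trivalent iron hydride that transfers a hydrogen atom to the terminal CH2 of the isopropenyl group (Markovnikov MHAT), giving the tertiary C4 radical that already carries C18 and C19; this radical adds to the C3 aldehyde carbon and the alkoxyl radical is reduced by divalent iron (or quenched by the solvent) and protonated. The closest known reaction types are the iron-mediated MHAT reductive cyclisation of alkene-tethered ketones and the MHAT coupling of unactivated alkenes with aldehydes. Ring A closes in the 6-exo-trig mode onto the carbonyl carbon, forming the C3–C4 bond, the quaternary C4 and the C3 carbinol in one operation. C3 is the only new stereocentre: a chair transition state anchored by the trans-diequatorial C5–C4 and C10–C1 bonds should put the small aldehyde hydrogen in the axial site (syn to H-1α and H-5α) and the oxygen equatorial, giving the 3β-alcohol, and because the addition is reversible the less hindered equatorial alkoxyl radical should also be the one that is trapped. The selectivity needed is hydrogen-atom transfer at the 1,1-disubstituted isopropenyl in preference to the trisubstituted enol acetate and the electron-poor trisubstituted enoate, which the steric and electronic preferences of MHAT should secure, and addition to the aldehyde only, which is secured by masking C8 as its enol acetate. C5 and C10 already hold their configurations in 10 (from steps 1 and 4), so the ring fusion is necessarily trans.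

Step 7
Reactants: 11 enol acetate
Product: 12 methyl 3β-hydroxy-8-oxo-17-norlabd-13E-en-15-oate (5α-H, 9α-H, 10β-methyl)
Conditions: NaOMe (0.5 equiv), MeOH, rt → 40 °C; AcOH quench
Reagents that add atoms: none
Why: Methoxide cleaves the enol acetate by transesterification to release the C8 ketone and, through the C8/C9 enolate, should equilibrate C9 to the epimer with the equatorial (β) side chain, which avoids the syn-axial contacts of an axial chain with the axial hydrogens on C1, C5 and C7; the methyl ester is inert to methanolysis.

Step 8
Reactants: 12 keto ester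
Product: 13 methyl 3β-hydroxylabda-8(17),13E-dien-15-oate
Conditions: Ph3PCH3Br (4 equiv), KN(SiMe3)2 (3.8 equiv), toluene–THF, 0 → 70 °C
Reagents that add atoms: methyltriphenylphosphonium bromide, C[P+](c1ccccc1)(c1ccccc1)c1ccccc1.[Br-]
Why: Wittig methylenation of the hindered C8 ketone with excess ylide (a transformation well established for 17-nor-8-oxolabdanes) installs C17, the C3 hydroxyl being carried as its alkoxide and C9 already holding its thermodynamically preferred configuration.

Step 9
Reactants: 13 hydroxy ester
Product: 15 3β-hydroxylabda-8(17),13E-dien-15-oic acid, via lithium carboxylate 14 (not isolated)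
Conditions: LiOH·H2O (5 equiv), THF–MeOH–H2O, 50 °C; then 0.5 M HCl to pH 4, 0 °C
Reagents that add atoms: lithium hydroxide, [Li+].[OH-]
Why: Saponification of the β,β-disubstituted enoate followed by cold, mild acidification should free the acid without migration of the acid-sensitive exocyclic alkene.

Step 10
Reactants: 15 hydroxy acid
Product: 17 3β-acetoxylabda-8(17),13E-dien-15-oic acid (target), via mixed acetic anhydride 16 (not isolated)
Conditions: Ac2O, pyridine, 4-(dimethylamino)pyridine (cat.), rt; then H2O–THF, rt
Reagents that add atoms: acetic anhydride, CC(=O)OC(C)=O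
Why: Acylation of the equatorial secondary alcohol with Ac2O/pyridine is routine, and the carboxyl group is converted only transiently into the mixed anhydride, which is hydrolysed back to the acid in the aqueous pyridine work-up.

**Compound list**

1 | (1R,5R)-(+)-verbenone, (1R,5R)-4,6,6-trimethylbicyclo[3.1.1]hept-3-en-2-one | CC1=CC(=O)[C@@H]2C[C@H]1C2(C)C | starting material
2 | vinylmagnesium bromide | C=C[Mg]Br | starting material
3 | bromomagnesium enolate of 4,6,6-trimethyl-4-vinylbicyclo[3.1.1]heptan-2-one (vinyl anti to the CMe2 bridge; formed in situ) | C=C[C@]1(C)C=C(O[Mg]Br)[C@@H]2C[C@H]1C2(C)C | intermediate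
4 | 4,6,6-trimethyl-2-(trimethylsilyloxy)-4-vinylbicyclo[3.1.1]hept-2-ene (bridgeheads as in 1, vinyl anti to the CMe2 bridge) | C=C[C@]1(C)C=C(O[Si](C)(C)C)[C@@H]2C[C@H]1C2(C)C | intermediate
5 | methyl vinyl ketone (but-3-en-2-one) | CC(=O)C=C | starting material
6 | 4,6,6-trimethyl-3-(3-oxobutyl)-4-vinylbicyclo[3.1.1]heptan-2-one (vinyl and oxobutyl anti to the CMe2 bridge; expected major epimer at the oxobutyl carbon) | C=C[C@]1(C)[C@H](CCC(C)=O)C(=O)[C@@H]2C[C@H]1C2(C)C | intermediate
7 | trimethyl phosphonoacetate | COC(=O)CP(=O)(OC)OC | starting material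
8 | methyl (2E)-3-methyl-5-(4,6,6-trimethyl-2-oxo-4-vinylbicyclo[3.1.1]hept-3-yl)pent-2-enoate (configuration as 6) | C=C[C@]1(C)[C@H](CC/C(C)=C/C(=O)OC)C(=O)[C@@H]2C[C@H]1C2(C)C | intermediate
9 | methyl (2E)-5-[2-acetoxy-6-methyl-5-(prop-1-en-2-yl)-6-vinylcyclohex-2-en-1-yl]-3-methylpent-2-enoate (isopropenyl trans to vinyl, side chain cis to vinyl) | C=C[C@]1(C)[C@H](CC/C(C)=C/C(=O)OC)C(OC(C)=O)=CC[C@H]1C(C)=C | intermediate
10 | methyl (2E)-5-[2-acetoxy-6-methyl-6-(3-oxopropyl)-5-(prop-1-en-2-yl)cyclohex-2-en-1-yl]-3-methylpent-2-enoate (configuration as 9) | O=CCC[C@]1(C)[C@H](CC/C(C)=C/C(=O)OC)C(OC(C)=O)=CC[C@H]1C(C)=C | intermediate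
11 | methyl 8-acetoxy-3β-hydroxy-17-nor-9βH-labda-7,13E-dien-15-oate | CC(=O)OC1=CC[C@H]2C(C)(C)[C@@H](O)CC[C@]2(C)[C@@H]1CC/C(C)=C/C(=O)OC | intermediate
12 | methyl 3β-hydroxy-8-oxo-17-norlabd-13E-en-15-oate | O=C1CC[C@H]2C(C)(C)[C@@H](O)CC[C@]2(C)[C@H]1CC/C(C)=C/C(=O)OC | intermediate
13 | methyl 3β-hydroxylabda-8(17),13E-dien-15-oate | C=C1CC[C@H]2C(C)(C)[C@@H](O)CC[C@]2(C)[C@H]1CC/C(C)=C/C(=O)OC | intermediate
14 | lithium 3β-hydroxylabda-8(17),13E-dien-15-oate (formed in situ) | C=C1CC[C@H]2C(C)(C)[C@@H](O)CC[C@]2(C)[C@H]1CC/C(C)=C/C(=O)[O-].[Li+] | intermediate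
15 | 3β-hydroxylabda-8(17),13E-dien-15-oic acid | C=C1CC[C@H]2C(C)(C)[C@@H](O)CC[C@]2(C)[C@H]1CC/C(C)=C/C(=O)O | intermediate
16 | acetic 3β-acetoxylabda-8(17),13E-dien-15-oic anhydride (formed in situ) | C=C1CC[C@H]2C(C)(C)[C@@H](OC(C)=O)CC[C@]2(C)[C@H]1CC/C(C)=C/C(=O)OC(C)=O | intermediate
17 | 3β-acetoxylabda-8(17),13E-dien-15-oic acid | C=C1CC[C@H]2C(C)(C)[C@@H](OC(C)=O)CC[C@]2(C)[C@H]1CC/C(C)=C/C(=O)O | target

**Totals**

Total step count: 10. Longest linear sequence: 10 steps (from 1).

**Steps most likely to fail**

1. Step 6 (key step). Risk: poor facial selectivity in the addition of the C4 radical to the aldehyde, so that the 3α-carbinol forms alongside the 3β one, aggravated by the reversibility of the addition. Fallback: C3 is set by hydride delivery instead of by the radical step. The epimeric mixture is carried through steps 7 and 8, so the fallback sets out from 13, accompanied by methyl 3α-hydroxylabda-8(17),13E-dien-15-oate F1. Oxidation of the mixture (Dess–Martin periodinane, NaHCO3, CH2Cl2) should converge on methyl 3-oxolabda-8(17),13E-dien-15-oate F2. Reduction with NaBH4 in MeOH at 0 °C, hydride entering axially from the α-face opposite the axial methyls on C4 and C10, should then return the equatorial 3β-alcohol, and the route is rejoined at 13.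

2. Step 4. Risk: the tertiary cation released by the fragmentation may persist long enough for hydride shift from the adjacent ring carbon and Wagner–Meerwein migration from the neighbouring quaternary centre, or be captured by acetate instead of losing a proton. Fallback: a nucleophile-assisted opening that leaves no free cation, setting out from 8. Me3SiI (from Me3SiCl and NaI, MeCN, 0 °C) should open the cyclobutyl ketone with iodide capture to methyl (2E)-5-[5-(2-iodopropan-2-yl)-6-methyl-2-(trimethylsilyloxy)-6-vinylcyclohex-2-en-1-yl]-3-methylpent-2-enoate F3. Aqueous work-up hydrolyses this to the iodo ketone methyl (2E)-5-[3-(2-iodopropan-2-yl)-2-methyl-6-oxo-2-vinylcyclohexyl]-3-methylpent-2-enoate F4. E2 elimination with DBU (toluene, 60 °C) should give the isopropenyl ketone methyl (2E)-3-methyl-5-[2-methyl-6-oxo-3-(prop-1-en-2-yl)-2-vinylcyclohexyl]pent-2-enoate F5. Kinetic enolisation at the ring methylene with KN(SiMe3)2 (THF, −78 °C) and O-acetylation with Ac2O then gives 9, where the route is rejoined.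

3. Step 7. Risk: insufficient thermodynamic bias at C9, the equilibration leaving a sizeable share of the epimer with the axial side chain. Fallback: kinetic instead of thermodynamic control, setting out from 12 accompanied by methyl 3β-hydroxy-8-oxo-17-nor-9βH-labd-13E-en-15-oate F6. Equilibrating silylation (Me3SiOTf, Et3N, CH2Cl2, 0 °C → rt) should convert both epimers into the same tetrasubstituted enol ether, methyl 3β,8-bis(trimethylsilyloxy)-17-norlabda-8,13E-dien-15-oate F7. Low-temperature protodesilylation (Bu4NF, AcOH, THF, −78 °C) should protonate C9 axially from the α-face, the β-face being screened by the axial C10 methyl, and free the C3 hydroxyl, so that the route is rejoined at 12.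

Further compounds
F1 | step 6 | methyl 3α-hydroxylabda-8(17),13E-dien-15-oate | C=C1CC[C@H]2C(C)(C)[C@H](O)CC[C@]2(C)[C@H]1CC/C(C)=C/C(=O)OC
F2 | step 6 | methyl 3-oxolabda-8(17),13E-dien-15-oate | C=C1CC[C@H]2C(C)(C)C(=O)CC[C@]2(C)[C@H]1CC/C(C)=C/C(=O)OC
F3 | step 4 | methyl (2E)-5-[5-(2-iodopropan-2-yl)-6-methyl-2-(trimethylsilyloxy)-6-vinylcyclohex-2-en-1-yl]-3-methylpent-2-enoate | C=C[C@]1(C)[C@H](CC/C(C)=C/C(=O)OC)C(O[Si](C)(C)C)=CC[C@H]1C(C)(C)I
F4 | step 4 | methyl (2E)-5-[3-(2-iodopropan-2-yl)-2-methyl-6-oxo-2-vinylcyclohexyl]-3-methylpent-2-enoate | C=C[C@]1(C)[C@H](CC/C(C)=C/C(=O)OC)C(=O)CC[C@H]1C(C)(C)I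
F5 | step 4 | methyl (2E)-3-methyl-5-[2-methyl-6-oxo-3-(prop-1-en-2-yl)-2-vinylcyclohexyl]pent-2-enoate | C=C[C@]1(C)[C@H](CC/C(C)=C/C(=O)OC)C(=O)CC[C@H]1C(C)=C
F6 | step 7 | methyl 3β-hydroxy-8-oxo-17-nor-9βH-labd-13E-en-15-oate | O=C1CC[C@H]2C(C)(C)[C@@H](O)CC[C@]2(C)[C@@H]1CC/C(C)=C/C(=O)OC
F7 | step 7 | methyl 3β,8-bis(trimethylsilyloxy)-17-norlabda-8,13E-dien-15-oate | C[Si](C)(C)OC1=C(CC/C(C)=C/C(=O)OC)[C@@]2(C)CC[C@H](O[Si](C)(C)C)C(C)(C)[C@@H]2CC1
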